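Time is what you watch in this flask, and it may stop paying early. The delta run is the asked flask itself, followed so far; gamma is a thinner, warmer run made earlier.

| setting | delta | gamma | flask |
|---|---|---|---|
| left-handed substrate | 0.050 M | 0.034 M | 0.050 M |
| right-handed substrate | 0.050 M | 0.034 M | 0.050 M |
| coupling partner | 0.075 M | 0.075 M | 0.0750 M |
| precatalyst | 50 µM | 50 µM | 50 µM |
| temperature | 20 °C | 26 °C | 20 °C |
| remark | the very flask that is asked about, followed so far | run made earlier |  |
| time |  |  | 2.5 h |

| delta: time / min | delta: left-handed product / % | gamma: time / min | gamma: left-handed product / % |
|---|---|---|---|
| 25.0 | 34.1 | 0.417 | 0.4 |
| 50.0 | 40.4 | 1.00 | 1.4 |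
| 60.0 | 41.8 | 2.00 | 3.7 |
| 90.0 | 43.4 | 3.00 | 6.9 |

(readings scatter by 0.3 percentage points)

- south: change nothing and wait 2.5 h more
- east: at 2.5 h add precatalyst, 100 % of the amount charged, then wait 2.5 h
- north-east: at 2.5 h take out 90 % of the left-handed product then present, then wait 2.5 h
- north-west: at 2.5 h add coupling partner, 50.0 % of the amount charged, then wait 2.5 h
- south-east: at 2.5 h raise the temperature by 10 K, then wait 2.5 h

- catalyst is single-handed; left-handed substrate and right-handed substrate are mirror images of each other, charged as a racemate, each of them at the stated concentration
- what is taken out of left-handed product is counted as made
- additions bring no volume worth counting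

- left-handed product, in percent of the left-handed substrate and right-handed substrate together first charged, at 2.5 h
- which option adds most left-handed product ("none" when 2 percentage points or less is all one gets) (south / east / north-east / north-west / south-east / none)
- left-handed product present, with what was taken out counted in, in percent of the left-handed substrate and right-handed substrate together first charged, after south
- left-handed product present, with what was taken out counted in, in percent of the left-handed substrate and right-handed substrate together first charged, after east

My reckoning, in slow motion:

1. First instants. Gamma climbs from 0.4 % at 0.417 min to 6.9 % at 3.00 min, and its gain per minute grows. I read that as catalyst still forming from precatalyst in gamma.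

2. Middle. Treat left-handed substrate as pseudo-first-order. Between the first two delta readings its constant is 0.0202 min⁻¹.

3. End. Between the last two delta readings the constant is 0.00724 min⁻¹, a fall by a factor 2.79.

4. The ledger. Each product takes one coupling partner, so [coupling partner] as charged can turn 75.0 % of the racemate into product of either hand: call this the partner cover. If left-handed product were its one use, the partner left would fall by a factor 1.29, which is less than the constant fell. But a single-handed catalyst may merely turn the right-handed substrate more slowly. The gap of 32 percentage points between cover and the last delta reading is smaller than the charge of that substrate, 50.0 % of the racemate. The readings can't separate this from a dying catalyst; I commit to the partner as limiting reagent.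

5. Options. Then "now" stands just above 43.4 %, and south and east stay near it. North-west lifts the cover to 112 %, past the whole racemate, so it can reach the 6.6 points of left-handed substrate unused at the last reading. I choose north-west.

The forecast gave 44.3 % for "now", 44.5 % after south and 48.9 % after east and chose east, holding that “Heat, partner or product removal won't revive dead catalyst.”

The flask gives 44.3 %, with 44.6 % after south and 44.6 % after east. The choice is north-west, which adds 5.7 points, against 0.31 points for east.

    coupling partner + catalyst + left-handed substrate → catalyst + left-handed product (k = 525 L² mol⁻² s⁻¹, Ea = 36.0 kJ mol⁻¹)
    coupling partner + catalyst + right-handed substrate → catalyst + right-handed product (k = 220 L² mol⁻² s⁻¹, Ea = 36.0 kJ mol⁻¹)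
    coupling partner + precatalyst → catalyst + spent reagent (k = 0.0389 L mol⁻¹ s⁻¹, Ea = 62.0 kJ mol⁻¹)
    (constants at 20 °C)

Left-handed substrate uses partner 1.7 times as fast as right-handed substrate at 12.1 min, but that ratio has drifted to 0.68 at 150 min. By then the two products in the flask hold 74.1 % of the racemate against the cover of 75.0 %, with partner at 1.07 % of its charge and catalyst at 98.5 % of the catalyst charged.

With 0.045 M of coupling partner, a neighbouring flask has a cover of 45.0 %. At 150 min it gives 29.4 % of left-handed product and 15.5 % of right-handed product, together 44.9 % of the racemate, with partner at 0.0523 % of its charge.

The numbers in the tables come from a simulation with made-up constants, noise included.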